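**Plan**

1. Retrosynthesis (halimane numbering: ring A = C1, C2(=O), C3, C4, C5, C10; ring B = C5–C10; C18 = ester carbon; side chain C11–C16): ring A is cut at C1–C2 and at C5–C10. This turns the cyclohexenone into a cyclobutanone (C2, C3, C4, C5) that carries on C5 a four-carbon tether (C6–C9) ending in the alkyne C10≡C1.
2. Enabling feature: in ring A the ketone C2 and the quaternary C4 are 1,3-related as in a 3,3-disubstituted cyclobutanone, and the enone C1=C10 lies between C2 and the fusion carbon C5 with its β-carbon C10 as the second fusion atom. Inserting the alkyne into the C2–C5 bond therefore makes ring A (four to six atoms) and ring B in one event.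
3. Further cuts: C5–C6 (hydrazone alkylation); the alkyne and C6 are folded back into a temporary cyclohexenone (opened in the forward direction by Eschenmoser–Tanabe fragmentation); C9–C11 (enolate alkylation); C8–CH3 (conjugate addition).
4. Forward order: side-chain iodide; temporary six-membered ring that sets C8 and C9 and is then opened to the acyclic alkynyl iodide; union with the cyclobutanone; rings A and B together in the key step; desilylation.
5. Stereochemistry: C13 from methyl (R)-3-methylglutarate; C8 by catalytic asymmetric conjugate addition; C9 by alkylation anti to the C8 methyl; C5 by the SAMP auxiliary; C4 by alkylation anti to a CH(OMe)2 placeholder for the ester, later oxidised to CO2Me; C5 passes through the key step with retention.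

Key step: step 19

Remark: the ligand antipode in step 5 (and the chiral amide antipode in the second fallback) is assumed to be the one that delivers the stated configuration; the epoxide 12 is carried as a mixture of epoxide faces.

**Route**

Step 1
Reactants: 1 methyl (R)-3-methylglutarate
Product: 2 methyl (R)-5-hydroxy-3-methylpentanoate
Conditions: BH3·SMe2, THF, 0 °C → rt
Reagents that add atoms: none
Why: Borane reduces the free carboxylic acid much faster than the methyl ester (chemoselective acid reduction), and the chiral-pool stereocentre C13 is not touched.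

Step 2
Reactants: 2 methyl (R)-5-hydroxy-3-methylpentanoate
Product: 3 methyl (S)-5-iodo-3-methylpentanoate
Conditions: I2, PPh3, imidazole, CH2Cl2, 0 °C → rt
Reagents that add atoms: iodine, II
Why: Appel-type iodination of a primary alcohol under neutral conditions; the descriptor changes only because of the CIP priorities.

Step 3
Reactants: 3 methyl (S)-5-iodo-3-methylpentanoate
Product: 4 (S)-5-iodo-3-methylpentan-1-ol
Conditions: iBu2AlH (2.2 equiv), CH2Cl2, −78 → −20 °C; aqueous potassium sodium tartrate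
Reagents that add atoms: none
Why: DIBAL reduction of the ester to the primary alcohol at low temperature, where the primary iodide is inert and the aluminium alkoxide should not cyclise to the tetrahydropyran.

Step 4
Reactants: 4 (S)-5-iodo-3-methylpentan-1-ol
Product: 5 tert-butyl{[(S)-5-iodo-3-methylpentyl]oxy}diphenylsilane
Conditions: TBDPSCl, imidazole, CH2Cl2, 0 °C → rt
Reagents that add atoms: tert-butyl(chloro)diphenylsilane, CC(C)(C)[Si](Cl)(c1ccccc1)c1ccccc1
Why: Standard silylation; the TBDPS ether is chosen because it must survive strong base, alkaline peroxide, aqueous acid and the hot rhodium step.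

Step 5
Reactants: 6 2-methylcyclohex-2-en-1-one
Product: 8 (R)-[(2,3-dimethylcyclohex-1-en-1-yl)oxy]trimethylsilane, via dimethylaluminium enolate 7 (not isolated)
Conditions: Me3Al, Cu(O2CC4H3S) (copper thiophene-2-carboxylate, 2 mol%), BINOL-derived phosphoramidite ligand (4 mol%), Et2O, −30 °C; then TMSOTf, THF, −30 → 0 °C
Reagents that add atoms: trimethylaluminium, C[Al](C)C; trimethylsilyl triflate, C[Si](C)(C)OS(=O)(=O)C(F)(F)F
Why: Copper-catalysed asymmetric conjugate addition of a methyl nucleophile to an α-substituted cyclohexenone, the ligand antipode directing methyl to the face that gives (R) at C8, followed by O-silylation that fixes the tetrasubstituted enolate regiochemistry.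

Step 6
Reactants: 8 (R)-[(2,3-dimethylcyclohex-1-en-1-yl)oxy]trimethylsilane; 5 tert-butyl{[(S)-5-iodo-3-methylpentyl]oxy}diphenylsilane
Product: 10 (2S,3R)-2-[(R)-5-(tert-butyldiphenylsilyloxy)-3-methylpentyl]-2,3-dimethylcyclohexan-1-one, via lithium enolate 9 (not isolated)
Conditions: MeLi, THF, 0 °C → rt; then 5, HMPA, −40 °C → rt
Reagents that add atoms: none
Why: Regiospecific lithium enolate generation from the silyl enol ether and C-alkylation by a primary iodide, which should enter anti to the pseudoaxial C8 methyl group and so set the quaternary C9 with the two methyl groups cis.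

Step 7
Reactants: 10 (2S,3R)-2-[(R)-5-(tert-butyldiphenylsilyloxy)-3-methylpentyl]-2,3-dimethylcyclohexan-1-one
Product: 11 (5R,6S)-6-[(R)-5-(tert-butyldiphenylsilyloxy)-3-methylpentyl]-5,6-dimethylcyclohex-2-en-1-one
Conditions: IBX (2 equiv), DMSO/PhF, 70 °C
Reagents that add atoms: none
Why: IBX-mediated α,β-dehydrogenation of a ketone, possible only on the CH2 side because the other α-carbon is quaternary.

Step 8
Reactants: 11 (5R,6S)-6-[(R)-5-(tert-butyldiphenylsilyloxy)-3-methylpentyl]-5,6-dimethylcyclohex-2-en-1-one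
Product: 12 (3S,4R)-3-[(R)-5-(tert-butyldiphenylsilyloxy)-3-methylpentyl]-3,4-dimethyl-7-oxabicyclo[4.1.0]heptan-2-one (mixture of epoxide faces)
Conditions: H2O2 (30% aq), NaOH (cat.), MeOH, 0 °C
Reagents that add atoms: hydrogen peroxide, OO
Why: Weitz–Scheffer nucleophilic epoxidation of the enone; the epoxide face is not controlled and is irrelevant because both epoxide carbons lose their configuration in step 9.

Step 9
Reactants: 12 (3S,4R)-3-[(R)-5-(tert-butyldiphenylsilyloxy)-3-methylpentyl]-3,4-dimethyl-7-oxabicyclo[4.1.0]heptan-2-one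
Product: 14 (3R,4S,7R)-9-(tert-butyldiphenylsilyloxy)-4-ethynyl-3,4,7-trimethylnonanal, via sulfonylhydrazone 13 (not isolated)
Conditions: 2,4-(O2N)2C6H3SO2NHNH2, THF, 0 °C; then pyridine, 0 °C → rt
Reagents that add atoms: none
Why: Eschenmoser–Tanabe fragmentation of the α,β-epoxy sulfonylhydrazone, which cleaves the former Cα–Cβ bond with loss of N2 and sulfinate to give the terminal alkyne on the quaternary carbon and the aldehyde at C6, leaving C8 and C9 untouched; the dinitroarylsulfonyl hydrazide fragments at low temperature and so spares the aldehyde.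

Step 10
Reactants: 14 (3R,4S,7R)-9-(tert-butyldiphenylsilyloxy)-4-ethynyl-3,4,7-trimethylnonanal
Product: 15 (3R,4S,7R)-9-(tert-butyldiphenylsilyloxy)-4-ethynyl-3,4,7-trimethylnonan-1-ol
Conditions: NaBH4, MeOH, 0 °C
Reagents that add atoms: none
Why: Chemoselective borohydride reduction of the aldehyde; alkyne and silyl ether are inert.

Step 11
Reactants: 15 (3R,4S,7R)-9-(tert-butyldiphenylsilyloxy)-4-ethynyl-3,4,7-trimethylnonan-1-ol
Product: 16 tert-butyl{[(3R,6S,7R)-6-ethynyl-9-iodo-3,6,7-trimethylnonyl]oxy}diphenylsilane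
Conditions: I2, PPh3, imidazole, CH2Cl2, 0 °C → rt
Reagents that add atoms: iodine, II
Why: Appel-type iodination of the primary alcohol under neutral conditions.

Step 12
Reactants: 17 methacrolein dimethyl acetal (3,3-dimethoxy-2-methylprop-1-ene)
Product: 18 rac-2,2-dichloro-3-(dimethoxymethyl)-3-methylcyclobutan-1-one
Conditions: Cl3CCOCl, Zn–Cu couple, Et2O/DME, rt
Reagents that add atoms: trichloroacetyl chloride, ClC(=O)C(Cl)(Cl)Cl
Why: [2+2] cycloaddition of dichloroketene, generated in situ, with a 1,1-disubstituted alkene, the carbonyl carbon bonding to the CH2 terminus so that the quaternary carbon ends up β to the ketone; the single racemic stereocentre disappears in step 13.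

Step 13
Reactants: 18 rac-2,2-dichloro-3-(dimethoxymethyl)-3-methylcyclobutan-1-one
Product: 19 3-(dimethoxymethyl)-3-methylcyclobutan-1-one
Conditions: Zn, NH4Cl, MeOH, rt
Reagents that add atoms: none
Why: Zinc-mediated reductive removal of both α-chlorine atoms under near-neutral conditions that should spare the acetal, giving the achiral, prochiral cyclobutanone.

Step 14
Reactants: 19 3-(dimethoxymethyl)-3-methylcyclobutan-1-one; 20 (S)-1-amino-2-(methoxymethyl)pyrrolidine (SAMP)
Product: 21 (S)-N-[3-(dimethoxymethyl)-3-methylcyclobutylidene]-2-(methoxymethyl)pyrrolidin-1-amine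
Conditions: neat, 4 Å molecular sieves, 60 °C
Reagents that add atoms: none
Why: Condensation of the ketone with the N-amino auxiliary to the SAMP hydrazone, obtained as C=N isomers that converge on deprotonation.

Step 15
Reactants: 21 (S)-N-[3-(dimethoxymethyl)-3-methylcyclobutylidene]-2-(methoxymethyl)pyrrolidin-1-amine; 16 tert-butyl{[(3R,6S,7R)-6-ethynyl-9-iodo-3,6,7-trimethylnonyl]oxy}diphenylsilane
Product: 23 (S)-N-{(2R,3S)-3-(dimethoxymethyl)-2-[(3R,4S,7R)-9-(tert-butyldiphenylsilyloxy)-4-ethynyl-3,4,7-trimethylnonyl]-3-methylcyclobutylidene}-2-(methoxymethyl)pyrrolidin-1-amine, via lithium azaenolate 22 (not isolated)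
Conditions: 21 (3.5 equiv), LiN(iPr)2 (3.5 equiv), THF, 0 °C; then 16 (1 equiv), −100 → −30 °C
Reagents that add atoms: none
Why: SAMP-hydrazone alkylation in which the auxiliary fixes the face of the azaenolate and hence C5, while the iodide should enter anti to the branched CH(OMe)2 group and so cis to the methyl group, fixing C4; only the azaenolate diastereomer in which both effects reinforce should alkylate quickly, which is why hydrazone and base are used in excess (one equivalent is also spent on the alkyne C–H).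

Step 16
Reactants: 23 (S)-N-{(2R,3S)-3-(dimethoxymethyl)-2-[(3R,4S,7R)-9-(tert-butyldiphenylsilyloxy)-4-ethynyl-3,4,7-trimethylnonyl]-3-methylcyclobutylidene}-2-(methoxymethyl)pyrrolidin-1-amine
Product: 25 (1S,2R)-2-[(3R,4S,7R)-9-(tert-butyldiphenylsilyloxy)-4-ethynyl-3,4,7-trimethylnonyl]-1-methyl-3-oxocyclobutane-1-carbaldehyde, via ketone acetal 24 (not isolated)
Conditions: sat. aq. (CO2H)2, Et2O, rt; then 2 M HCl, THF, rt
Reagents that add atoms: water, O
Why: Mild acidic hydrolysis, first of the hydrazone (oxalic acid, which should leave the α-stereocentre C5 intact) and then of the dimethyl acetal; the aldehyde sits on a quaternary carbon and cannot epimerise.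

Step 17
Reactants: 25 (1S,2R)-2-[(3R,4S,7R)-9-(tert-butyldiphenylsilyloxy)-4-ethynyl-3,4,7-trimethylnonyl]-1-methyl-3-oxocyclobutane-1-carbaldehyde
Product: 26 (1S,2R)-2-[(3R,4S,7R)-9-(tert-butyldiphenylsilyloxy)-4-ethynyl-3,4,7-trimethylnonyl]-1-methyl-3-oxocyclobutane-1-carboxylic acid
Conditions: NaClO2, NaH2PO4, 2-methyl-2-butene, tBuOH/H2O, 0 °C → rt
Reagents that add atoms: sodium chlorite, [Na+].[O-]Cl=O
Why: Pinnick oxidation of the aldehyde under buffered conditions that tolerate ketone, alkyne and the α-stereocentre.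

Step 18
Reactants: 26 (1S,2R)-2-[(3R,4S,7R)-9-(tert-butyldiphenylsilyloxy)-4-ethynyl-3,4,7-trimethylnonyl]-1-methyl-3-oxocyclobutane-1-carboxylic acid
Product: 27 methyl (1S,2R)-2-[(3R,4S,7R)-9-(tert-butyldiphenylsilyloxy)-4-ethynyl-3,4,7-trimethylnonyl]-1-methyl-3-oxocyclobutane-1-carboxylate
Conditions: MeI, KHCO3, DMF, rt
Reagents that add atoms: iodomethane, CI
Why: O-alkylation of the carboxylate, which is insensitive to the neopentyl hindrance, with a base too weak to enolise the cyclobutanone.

Step 19
Reactants: 27 methyl (1S,2R)-2-[(3R,4S,7R)-9-(tert-butyldiphenylsilyloxy)-4-ethynyl-3,4,7-trimethylnonyl]-1-methyl-3-oxocyclobutane-1-carboxylate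
Product: 28 methyl (1S,5S,6R,8aS)-5-[(R)-5-(tert-butyldiphenylsilyloxy)-3-methylpentyl]-1,5,6-trimethyl-3-oxo-1,2,3,5,6,7,8,8a-octahydronaphthalene-1-carboxylate
Conditions: [Rh(CO)2Cl]2 (5 mol%), PMe2Ph (20 mol%), 1,4-dioxane, 130 °C, sealed tube
Reagents that add atoms: none
Why: Monovalent rhodium inserts into a C(O)–C bond of the cyclobutanone (the acyl rhodacycle can move to the hindered C2–C5 side by CO extrusion and re-insertion), the tethered alkyne inserts, and C–C reductive elimination releases the catalyst. The closest known reaction type is the rhodium-catalysed intramolecular cut-and-sew carboacylation of alkynes by cyclobutanones tethered at the α-carbon, which gives cyclohexenone-fused bicycles. Ring A arises by two-atom ring expansion of the four-membered ketone, C10 and C1 being stitched between C5 and C2, and ring B closes in the same event by 6-exo-dig carbometalation across the tether C6–C9. No new stereocentre is created: C5 should keep its configuration because oxidative addition, migratory insertion and reductive elimination proceed with retention at that sp3 carbon, and C4, C8, C9 and C13 are spectators. The step needs cleavage on the substituted side of the ketone and the C2–C1/C5–C10 connectivity, both secured by the tether since the alternative would place the alkene at a bridgehead, and it needs C5 not to epimerise, which the neutral base-free medium should secure; decarbonylation is the expected competitor and is held back by the small electron-rich phosphine.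

Step 20
Reactants: 28 methyl (1S,5S,6R,8aS)-5-[(R)-5-(tert-butyldiphenylsilyloxy)-3-methylpentyl]-1,5,6-trimethyl-3-oxo-1,2,3,5,6,7,8,8a-octahydronaphthalene-1-carboxylate
Product: 29 methyl (1S,5S,6R,8aS)-5-[(R)-5-hydroxy-3-methylpentyl]-1,5,6-trimethyl-3-oxo-1,2,3,5,6,7,8,8a-octahydronaphthalene-1-carboxylate (CNP0157174.1)
Conditions: HF·pyridine, THF/pyridine, 0 °C → rt
Reagents that add atoms: none
Why: Fluoride cleavage of the silyl ether under non-basic conditions, chosen so that the γ-stereocentre C5 is not exposed to dienolate formation.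

**Compound list**

1 | methyl (R)-3-methylglutarate | COC(=O)C[C@H](C)CC(=O)O | starting material
2 | methyl (R)-5-hydroxy-3-methylpentanoate | COC(=O)C[C@H](C)CCO | intermediate
3 | methyl (S)-5-iodo-3-methylpentanoate | COC(=O)C[C@H](C)CCI | intermediate
4 | (S)-5-iodo-3-methylpentan-1-ol | OCC[C@H](C)CCI | intermediate
5 | tert-butyl{[(S)-5-iodo-3-methylpentyl]oxy}diphenylsilane | CC(C)(C)[Si](c1ccccc1)(c1ccccc1)OCC[C@H](C)CCI | intermediate
6 | 2-methylcyclohex-2-en-1-one | CC1=CCCCC1=O | starting material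
7 | dimethylaluminium (R)-2,3-dimethylcyclohex-1-en-1-olate | C[Al](C)OC1=C(C)[C@H](C)CCC1 | intermediate
8 | (R)-[(2,3-dimethylcyclohex-1-en-1-yl)oxy]trimethylsilane | C[Si](C)(C)OC1=C(C)[C@H](C)CCC1 | intermediate
9 | lithium (R)-2,3-dimethylcyclohex-1-en-1-olate | [Li]OC1=C(C)[C@H](C)CCC1 | intermediate
10 | (2S,3R)-2-[(R)-5-(tert-butyldiphenylsilyloxy)-3-methylpentyl]-2,3-dimethylcyclohexan-1-one | O=C1CCC[C@@H](C)[C@]1(C)CC[C@@H](C)CCO[Si](c2ccccc2)(c2ccccc2)C(C)(C)C | intermediate
11 | (5R,6S)-6-[(R)-5-(tert-butyldiphenylsilyloxy)-3-methylpentyl]-5,6-dimethylcyclohex-2-en-1-one | O=C1C=CC[C@@H](C)[C@]1(C)CC[C@@H](C)CCO[Si](c2ccccc2)(c2ccccc2)C(C)(C)C | intermediate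
12 | (3S,4R)-3-[(R)-5-(tert-butyldiphenylsilyloxy)-3-methylpentyl]-3,4-dimethyl-7-oxabicyclo[4.1.0]heptan-2-one (mixture of epoxide faces) | O=C1C2OC2C[C@@H](C)[C@]1(C)CC[C@@H](C)CCO[Si](c3ccccc3)(c3ccccc3)C(C)(C)C | intermediate
13 | 2,4-dinitrobenzenesulfonylhydrazone of 12 | [O-][N+](=O)c1ccc(S(=O)(=O)NN=C2C3OC3C[C@@H](C)[C@]2(C)CC[C@@H](C)CCO[Si](c4ccccc4)(c4ccccc4)C(C)(C)C)c(c1)[N+](=O)[O-] | intermediate
14 | (3R,4S,7R)-9-(tert-butyldiphenylsilyloxy)-4-ethynyl-3,4,7-trimethylnonanal | O=CC[C@@H](C)[C@](C#C)(C)CC[C@@H](C)CCO[Si](c1ccccc1)(c1ccccc1)C(C)(C)C | intermediate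
15 | (3R,4S,7R)-9-(tert-butyldiphenylsilyloxy)-4-ethynyl-3,4,7-trimethylnonan-1-ol | OCC[C@@H](C)[C@](C#C)(C)CC[C@@H](C)CCO[Si](c1ccccc1)(c1ccccc1)C(C)(C)C | intermediate
16 | tert-butyl{[(3R,6S,7R)-6-ethynyl-9-iodo-3,6,7-trimethylnonyl]oxy}diphenylsilane | ICC[C@@H](C)[C@](C#C)(C)CC[C@@H](C)CCO[Si](c1ccccc1)(c1ccccc1)C(C)(C)C | intermediate
17 | methacrolein dimethyl acetal (3,3-dimethoxy-2-methylprop-1-ene) | C=C(C)C(OC)OC | starting material
18 | rac-2,2-dichloro-3-(dimethoxymethyl)-3-methylcyclobutan-1-one | O=C1CC(C)(C(OC)OC)C1(Cl)Cl | intermediate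
19 | 3-(dimethoxymethyl)-3-methylcyclobutan-1-one (achiral) | O=C1CC(C)(C(OC)OC)C1 | intermediate
20 | (S)-1-amino-2-(methoxymethyl)pyrrolidine (SAMP) | COC[C@@H]1CCCN1N | starting material
21 | (S)-N-[3-(dimethoxymethyl)-3-methylcyclobutylidene]-2-(methoxymethyl)pyrrolidin-1-amine | COC[C@@H]1CCCN1N=C1CC(C)(C(OC)OC)C1 | intermediate
22 | lithium azaenolate of 21 (both diastereomers at the ring carbon) | COC[C@@H]1CCCN1N([Li])C1=CC(C)(C(OC)OC)C1 | intermediate
23 | (S)-N-{(2R,3S)-3-(dimethoxymethyl)-2-[(3R,4S,7R)-9-(tert-butyldiphenylsilyloxy)-4-ethynyl-3,4,7-trimethylnonyl]-3-methylcyclobutylidene}-2-(methoxymethyl)pyrrolidin-1-amine | COC(OC)[C@@]1(C)CC(=NN2CCC[C@H]2COC)[C@@H]1CC[C@@H](C)[C@](C#C)(C)CC[C@@H](C)CCO[Si](c3ccccc3)(c3ccccc3)C(C)(C)C | intermediate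
24 | (2R,3S)-3-(dimethoxymethyl)-2-[(3R,4S,7R)-9-(tert-butyldiphenylsilyloxy)-4-ethynyl-3,4,7-trimethylnonyl]-3-methylcyclobutan-1-one | COC(OC)[C@@]1(C)CC(=O)[C@@H]1CC[C@@H](C)[C@](C#C)(C)CC[C@@H](C)CCO[Si](c2ccccc2)(c2ccccc2)C(C)(C)C | intermediate
25 | (1S,2R)-2-[(3R,4S,7R)-9-(tert-butyldiphenylsilyloxy)-4-ethynyl-3,4,7-trimethylnonyl]-1-methyl-3-oxocyclobutane-1-carbaldehyde | O=C[C@@]1(C)CC(=O)[C@@H]1CC[C@@H](C)[C@](C#C)(C)CC[C@@H](C)CCO[Si](c2ccccc2)(c2ccccc2)C(C)(C)C | intermediate
26 | (1S,2R)-2-[(3R,4S,7R)-9-(tert-butyldiphenylsilyloxy)-4-ethynyl-3,4,7-trimethylnonyl]-1-methyl-3-oxocyclobutane-1-carboxylic acid | OC(=O)[C@@]1(C)CC(=O)[C@@H]1CC[C@@H](C)[C@](C#C)(C)CC[C@@H](C)CCO[Si](c2ccccc2)(c2ccccc2)C(C)(C)C | intermediate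
27 | methyl (1S,2R)-2-[(3R,4S,7R)-9-(tert-butyldiphenylsilyloxy)-4-ethynyl-3,4,7-trimethylnonyl]-1-methyl-3-oxocyclobutane-1-carboxylate | COC(=O)[C@@]1(C)CC(=O)[C@@H]1CC[C@@H](C)[C@](C#C)(C)CC[C@@H](C)CCO[Si](c2ccccc2)(c2ccccc2)C(C)(C)C | intermediate
28 | methyl (1S,5S,6R,8aS)-5-[(R)-5-(tert-butyldiphenylsilyloxy)-3-methylpentyl]-1,5,6-trimethyl-3-oxo-1,2,3,5,6,7,8,8a-octahydronaphthalene-1-carboxylate | COC(=O)[C@@]1(C)CC(=O)C=C2[C@@H]1CC[C@@H](C)[C@]2(C)CC[C@@H](C)CCO[Si](c3ccccc3)(c3ccccc3)C(C)(C)C | intermediate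
29 | methyl (1S,5S,6R,8aS)-5-[(R)-5-hydroxy-3-methylpentyl]-1,5,6-trimethyl-3-oxo-1,2,3,5,6,7,8,8a-octahydronaphthalene-1-carboxylate (CNP0157174.1) | COC(=O)[C@@]1(C)CC(=O)C=C2[C@@H]1CC[C@@H](C)[C@]2(C)CC[C@@H](C)CCO | target

**Step count and risks**

Total step count: 20. Longest linear sequence: 16 steps (steps 1–4, 6–11 and 15–20, from 1 to 29).

Steps most likely to fail:

Step 19. The terminal alkyne may be diverted on monovalent rhodium into vinylidene formation or oligomerisation, and loss of CO from the rhodacycle may outrun alkyne insertion. The fallback caps the alkyne with silicon so that the substrate is an internal alkyne. It sets out from 23: selective metalation of the alkyne C–H (EtMgBr, THF, 0 °C → rt) and quenching with Me3SiCl should give the C-silylated hydrazone F1. The same two-stage acid hydrolysis should pass through the silylalkynyl ketone acetal F2 to the silylalkynyl keto aldehyde F3. Pinnick oxidation should give the silylalkynyl keto acid F4, and MeI/KHCO3 the silylalkynyl keto ester F5. The rhodium-catalysed cut-and-sew reaction of F5 should give the 2-trimethylsilyl enone F6. Acid protodesilylation (CF3CO2H, CH2Cl2, 0 °C), as practised on α-silyl enones from Pauson–Khand reactions, comes back to the route at 28.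

Step 15. Facial discrimination between the methyl and the dimethoxymethyl group may be insufficient, or the matched azaenolate may fail to outpace the mismatched one, either of which would erode the C4/C5 configuration; slow C-alkylation by the unactivated iodide would also let proton transfer compete. The fallback moves the enantio-determining event to the deprotonation and uses a faster electrophile. It sets out from 19 and 15: enantiotopic deprotonation of 19 with LiN[CH(CH3)Ph]2 (the antipode that leads to the S enol ether) with Me3SiCl present, THF, −100 °C, should give the (S)-silyl enol ether F7. Alcohol 15 with Tf2O and 2,6-lutidine (CH2Cl2, −78 °C) should give the primary triflate F8. MeLi converts F7 into the lithium enolate F9, which should be alkylated by F8 at −78 °C anti to the dimethoxymethyl group. This comes back to the route at 24, isolated in this case and hydrolysed with 2 M HCl to 25.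

Step 9. Condensation at the ketone next to the quaternary carbon may be slow, and the liberated aldehyde may be attacked by unreacted hydrazide. The fallback opens the ring oxidatively and builds the alkyne by homologation. It sets out from 11: ozonolysis with borohydride work-up (O3, CH2Cl2/MeOH, −78 °C; NaBH4) should give the triol F10. Glycol cleavage (NaIO4, THF/H2O) should remove one carbon and give the hydroxy aldehyde in its closed form, the lactol F11. Ohira–Bestmann homologation (dimethyl (1-diazo-2-oxopropyl)phosphonate, K2CO3, MeOH) of the lactol comes back to the route at 15.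

Further compounds
F1 | step 19 | C-trimethylsilyl alkyne analogue of hydrazone 23 | COC(OC)[C@@]1(C)CC(=NN2CCC[C@H]2COC)[C@@H]1CC[C@@H](C)[C@](C#C[Si](C)(C)C)(C)CC[C@@H](C)CCO[Si](c3ccccc3)(c3ccccc3)C(C)(C)C
F2 | step 19 | C-trimethylsilyl alkyne analogue of ketone acetal 24 | COC(OC)[C@@]1(C)CC(=O)[C@@H]1CC[C@@H](C)[C@](C#C[Si](C)(C)C)(C)CC[C@@H](C)CCO[Si](c2ccccc2)(c2ccccc2)C(C)(C)C
F3 | step 19 | C-trimethylsilyl alkyne analogue of keto aldehyde 25 | O=C[C@@]1(C)CC(=O)[C@@H]1CC[C@@H](C)[C@](C#C[Si](C)(C)C)(C)CC[C@@H](C)CCO[Si](c2ccccc2)(c2ccccc2)C(C)(C)C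
F4 | step 19 | C-trimethylsilyl alkyne analogue of keto acid 26 | OC(=O)[C@@]1(C)CC(=O)[C@@H]1CC[C@@H](C)[C@](C#C[Si](C)(C)C)(C)CC[C@@H](C)CCO[Si](c2ccccc2)(c2ccccc2)C(C)(C)C
F5 | step 19 | C-trimethylsilyl alkyne analogue of keto ester 27 | COC(=O)[C@@]1(C)CC(=O)[C@@H]1CC[C@@H](C)[C@](C#C[Si](C)(C)C)(C)CC[C@@H](C)CCO[Si](c2ccccc2)(c2ccccc2)C(C)(C)C
F6 | step 19 | analogue of 28 with trimethylsilyl on the enone α-carbon (C1 of ring A) | COC(=O)[C@@]1(C)CC(=O)C([Si](C)(C)C)=C2[C@@H]1CC[C@@H](C)[C@]2(C)CC[C@@H](C)CCO[Si](c3ccccc3)(c3ccccc3)C(C)(C)C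
F7 | step 15 | (S)-{[3-(dimethoxymethyl)-3-methylcyclobut-1-en-1-yl]oxy}trimethylsilane | COC(OC)[C@@]1(C)CC(O[Si](C)(C)C)=C1
F8 | step 15 | (3R,4S,7R)-9-(tert-butyldiphenylsilyloxy)-4-ethynyl-3,4,7-trimethylnonyl trifluoromethanesulfonate | O=S(=O)(OCC[C@@H](C)[C@](C#C)(C)CC[C@@H](C)CCO[Si](c1ccccc1)(c1ccccc1)C(C)(C)C)C(F)(F)F
F9 | step 15 | lithium (S)-3-(dimethoxymethyl)-3-methylcyclobut-1-en-1-olate | COC(OC)[C@@]1(C)CC(O[Li])=C1
F10 | step 9 | triol from ozonolysis and reduction of 11 (carbinol centre as a mixture) | OCC[C@@H](C)[C@](C(O)CO)(C)CC[C@@H](C)CCO[Si](c1ccccc1)(c1ccccc1)C(C)(C)C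
F11 | step 9 | (3S,4R)-3-[(R)-5-(tert-butyldiphenylsilyloxy)-3-methylpentyl]-3,4-dimethyltetrahydro-2H-pyran-2-ol (lactol, anomer mixture) | OC1OCC[C@@H](C)[C@]1(C)CC[C@@H](C)CCO[Si](c2ccccc2)(c2ccccc2)C(C)(C)C
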